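**Strategy**

The octanoic acid arm is disconnected at the bond between C6 of the chromanone benzene ring and the benzylic carbon. C6 lies between the C5 hydroxyl and the C7 methoxyl, and the carboxyl carbon can reach the C5 oxygen, so this array is a masked 4-pentylchroman-2-one. An iminium-catalysed Friedel–Crafts alkylation of 5-methoxyresorcinol with (E)-oct-2-enal, closed in the same flask to the lactol, forms the C6–C bond and the O–C bond, sets the R benzylic centre and differentiates the three phenolic oxygens in one operation. Both partners are commercial and unprotected; the pyranone ring and the C8 prenyl group follow on the lactone.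

Key step: step 1

Remark: tricyclic compounds are numbered as pyrano[2,3-f]chromenes (O1 and C2 to C4 the lactone ring, C5 and C6 the remaining benzene positions, O7 and C8 to C10 the pyranone ring); the lactol of step 1 is carried on as its anomeric mixture because its anomeric carbon becomes the lactone carbonyl in step 2.

**Route**

Step 1
Reactants: 1 5-methoxyresorcinol; 2 (E)-oct-2-enal
Product: 6 (4R)-7-hydroxy-5-methoxy-4-pentylchroman-2-ol, via iminium ion 3 (not isolated), via enamine 4 (not isolated), via hydroxy aldehyde 5 (not isolated)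
Conditions: (S)-2-[diphenyl(trimethylsilyloxy)methyl]pyrrolidine (20 mol %), PhCO2H (20 mol %), 1 (2 equiv), CH2Cl2, 0 °C
Reagents that add atoms: none
Why: The amine and 2 condense to the (E)-configured s-trans iminium ion 3, whose C(Ph)2OSiMe3 group covers one face of the β-carbon; the ring carbon of 1 between a hydroxyl and the methoxyl adds to the open face, rearomatisation gives enamine 4, and protonation and hydrolysis release aldehyde 5 and the catalyst. The neighbouring phenolic oxygen then adds to the aldehyde in a 6-exo-trig hemiacetalisation, which closes the only new ring and gives 6. The closest known reaction type is the diarylprolinol silyl ether-catalysed Friedel–Crafts alkylation and hemiacetalisation of naphthols and electron-rich phenols with enals. C4 is set by the catalyst: with the (S)-amine, attack anti to the silyloxydiphenylmethyl group on the (E)-enal should place aryl, CH2 and pentyl in the R arrangement. The step needs attack para to one hydroxyl and not between the two hydroxyls, which is favoured by two equivalent sites against one and by the stronger para donation of hydroxyl over methoxyl, and it needs mono-alkylation, which the excess of 1 and the removal of the aldehyde as lactol should secure.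

Step 2
Reactants: 6 (4R)-7-hydroxy-5-methoxy-4-pentylchroman-2-ol
Product: 7 (4R)-7-hydroxy-5-methoxy-4-pentylchroman-2-one
Conditions: pyridinium chlorochromate C5H5NH[CrO3Cl] (1.5 equiv), NaOAc, 4 Å molecular sieves, CH2Cl2, 0 °C → rt
Reagents that add atoms: none
Why: Chromate-ester oxidation of a lactol to the lactone by hexavalent chromium is fast under buffered conditions, the phenol has no oxidisable C–H and its para position is blocked, and the C4 centre is not touched.

Step 3
Reactants: 7 (4R)-7-hydroxy-5-methoxy-4-pentylchroman-2-one; 8 tigloyl chloride, (E)-2-methylbut-2-enoyl chloride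
Product: 9 (4R)-7-hydroxy-5-methoxy-8-[(2E)-2-methylbut-2-enoyl]-4-pentylchroman-2-one
Conditions: AlCl3 (3 equiv), then 8 (1.2 equiv), CH2Cl2–PhNO2, 0 °C → rt; cold 1 M HCl quench
Reagents that add atoms: none
Why: Friedel–Crafts C-acylation of the aluminium phenoxide should go to C8, which is ortho to the hydroxyl, para to the methoxyl and less hindered than C6, while the chelated product ketone resists a second acylation and the low temperature keeps the o-hydroxyaryl enone from closing on the Lewis acid.

Step 4
Reactants: 9 (4R)-7-hydroxy-5-methoxy-8-[(2E)-2-methylbut-2-enoyl]-4-pentylchroman-2-one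
Product: 10 (4R,8R,9S)-5-methoxy-8,9-dimethyl-4-pentyl-3,4,8,9-tetrahydro-2H,10H-pyrano[2,3-f]chromene-2,10-dione (cis-dimethyl)
Conditions: (−)-quinine (20 mol %), PhCl, 15 °C
Reagents that add atoms: none
Why: In this cinchona alkaloid-catalysed intramolecular oxa-Michael addition (6-endo-trig) of an o-tigloylphenol, the quinuclidine nitrogen takes the phenol proton in an ion pair held by the secondary hydroxyl of the alkaloid, so the phenoxide adds to one face of the (E)-enone and should set C8 as R (the sense known for quinine in such closures, to be confirmed on 10, with quinidine as the control), and kinetic protonation of the enol sets C9 cis to it.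

Step 5
Reactants: 10 (4R,8R,9S)-cis-dimethyl tricycle
Product: 11 (4R,8R,9R)-5-methoxy-8,9-dimethyl-4-pentyl-3,4,8,9-tetrahydro-2H,10H-pyrano[2,3-f]chromene-2,10-dione (trans-dimethyl)
Conditions: MgI2 (1.2 equiv), Et3N (0.3 equiv), CH2Cl2–Et2O, rt
Reagents that add atoms: none
Why: Thermodynamic epimerisation α to the ketone through the magnesium enolate (soft enolisation) inverts only C9 and should lead to the more stable trans isomer with both methyls equatorial, while C8 keeps its configuration because the pyranone ring stays closed; residual 10 is separated and resubmitted.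

Step 6
Reactants: 11 (4R,8R,9R)-trans-dimethyl tricycle
Product: 12 (4R,8R,9R)-6-iodo-5-methoxy-8,9-dimethyl-4-pentyl-3,4,8,9-tetrahydro-2H,10H-pyrano[2,3-f]chromene-2,10-dione
Conditions: NIS (1.05 equiv), CF3CO2H (10 mol %), MeCN, 0 °C → rt, dark
Reagents that add atoms: N-iodosuccinimide, O=C1CCC(=O)N1I
Why: Electrophilic aromatic iodination can only go to C6, the single unsubstituted ring carbon, which is ortho to the methoxyl and to the pyranone ether oxygen, and the ketone and lactone α-positions do not react under these non-enolising conditions.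

Step 7
Reactants: 12 (4R,8R,9R)-6-iodo tricycle; 13 tributyl(3-methylbut-2-en-1-yl)stannane
Product: 14 (4R,8R,9R)-5-methoxy-8,9-dimethyl-6-(3-methylbut-2-en-1-yl)-4-pentyl-3,4,8,9-tetrahydro-2H,10H-pyrano[2,3-f]chromene-2,10-dione
Conditions: Pd(PPh3)4 (10 mol %), dry degassed DMF, 90 °C
Reagents that add atoms: none
Why: Stille coupling of an aryl iodide flanked by two ether oxygens with an allylic stannane proceeds by oxidative addition to zerovalent palladium, transmetalation and reductive elimination at the less hindered allyl terminus, which should give the linear prenyl group at C6 without any base that could epimerise C9 or open either heterocycle.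

Step 8
Reactants: 14 (4R,8R,9R)-6-prenyl tricycle
Product: 16 (3R)-3-[(2R,3R)-5-hydroxy-7-methoxy-2,3-dimethyl-8-(3-methylbut-2-en-1-yl)-4-oxo-3,4-dihydro-2H-chromen-6-yl]octanoic acid, via dilithium salt 15 (not isolated)
Conditions: LiOH·H2O (3 equiv), THF–H2O, 0 °C; then 1 M HCl to pH 3, 0 °C
Reagents that add atoms: lithium hydroxide (hydroxide in water), [Li+].[OH-]
Why: Saponification of the aryl lactone is much faster than enolisation of the ketone, the phenoxide and carboxylate in 15 then protect the chromanone against retro-oxa-Michael opening, and cold acidification should give the acid, whose C5 hydroxyl stays hydrogen-bonded to the C4 ketone and does not relactonise, with no stereocentre touched.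

**Compound list**

1 | 5-methoxyresorcinol (5-methoxybenzene-1,3-diol) | COc1cc(O)cc(O)c1 | starting material
2 | (E)-oct-2-enal | CCCCC/C=C/C=O | starting material
3 | (2S)-2-[diphenyl(trimethylsilyloxy)methyl]-1-[(2E)-oct-2-en-1-ylidene]pyrrolidin-1-ium benzoate (E-iminium ion) | CCCCC/C=C/C=[N+]1/[C@H](C(c2ccccc2)(c2ccccc2)O[Si](C)(C)C)CCC1.[O-]C(=O)c1ccccc1 | intermediate
4 | (2S)-1-[(1E,3R)-3-(2,4-dihydroxy-6-methoxyphenyl)oct-1-en-1-yl]-2-[diphenyl(trimethylsilyloxy)methyl]pyrrolidine (enamine) | CCCCC[C@H](/C=C/N1CCC[C@H]1C(c1ccccc1)(c1ccccc1)O[Si](C)(C)C)c1c(O)cc(O)cc1OC | intermediate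
5 | (3R)-3-(2,4-dihydroxy-6-methoxyphenyl)octanal | CCCCC[C@H](CC=O)c1c(O)cc(O)cc1OC | intermediate
6 | (4R)-7-hydroxy-5-methoxy-4-pentylchroman-2-ol (lactol, both anomers) | CCCCC[C@@H]1CC(O)Oc2cc(O)cc(OC)c12 | intermediate
7 | (4R)-7-hydroxy-5-methoxy-4-pentylchroman-2-one | CCCCC[C@@H]1CC(=O)Oc2cc(O)cc(OC)c12 | intermediate
8 | tigloyl chloride, (E)-2-methylbut-2-enoyl chloride | C/C=C(\C)C(Cl)=O | starting material
9 | (4R)-7-hydroxy-5-methoxy-8-[(2E)-2-methylbut-2-enoyl]-4-pentylchroman-2-one | CCCCC[C@@H]1CC(=O)Oc2c(C(=O)/C(C)=C/C)c(O)cc(OC)c12 | intermediate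
10 | (4R,8R,9S)-5-methoxy-8,9-dimethyl-4-pentyl-3,4,8,9-tetrahydro-2H,10H-pyrano[2,3-f]chromene-2,10-dione (cis) | CCCCC[C@@H]1CC(=O)Oc2c1c(OC)cc1O[C@H](C)[C@H](C)C(=O)c21 | intermediate
11 | (4R,8R,9R)-5-methoxy-8,9-dimethyl-4-pentyl-3,4,8,9-tetrahydro-2H,10H-pyrano[2,3-f]chromene-2,10-dione (trans) | CCCCC[C@@H]1CC(=O)Oc2c1c(OC)cc1O[C@H](C)[C@@H](C)C(=O)c21 | intermediate
12 | (4R,8R,9R)-6-iodo-5-methoxy-8,9-dimethyl-4-pentyl-3,4,8,9-tetrahydro-2H,10H-pyrano[2,3-f]chromene-2,10-dione | CCCCC[C@@H]1CC(=O)Oc2c1c(OC)c(I)c1O[C@H](C)[C@@H](C)C(=O)c21 | intermediate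
13 | tributyl(3-methylbut-2-en-1-yl)stannane | CCCC[Sn](CCCC)(CCCC)CC=C(C)C | starting material
14 | (4R,8R,9R)-5-methoxy-8,9-dimethyl-6-(3-methylbut-2-en-1-yl)-4-pentyl-3,4,8,9-tetrahydro-2H,10H-pyrano[2,3-f]chromene-2,10-dione | CCCCC[C@@H]1CC(=O)Oc2c1c(OC)c(CC=C(C)C)c1O[C@H](C)[C@@H](C)C(=O)c21 | intermediate
15 | dilithium (3R)-3-[(2R,3R)-7-methoxy-2,3-dimethyl-8-(3-methylbut-2-en-1-yl)-5-oxido-4-oxochroman-6-yl]octanoate | CCCCC[C@H](CC(=O)[O-])c1c([O-])c2c(c(CC=C(C)C)c1OC)O[C@H](C)[C@@H](C)C2=O.[Li+].[Li+] | intermediate
16 | (3R)-3-[(2R,3R)-5-hydroxy-7-methoxy-2,3-dimethyl-8-(3-methylbut-2-en-1-yl)-4-oxo-3,4-dihydro-2H-chromen-6-yl]octanoic acid | CCCCC[C@H](CC(=O)O)c1c(O)c2c(c(CC=C(C)C)c1OC)O[C@H](C)[C@@H](C)C2=O | target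

Total step count: 8
Longest linear sequence: 8 steps (1 and 2 to 16)

**Steps most likely to fail**

Step 1. The iminium ion may attack the ring carbon between the two hydroxyls, the still electron-rich lactol may be alkylated a second time, or enantiocontrol may be lost through reversible or uncatalysed addition. The fallback sets out from 1 and builds the lactone ring by condensation and asymmetric reduction in place of conjugate addition.
- Pechmann condensation of 1 with ethyl 3-oxooctanoate (MeSO3H, 0 °C to rt) should give 7-hydroxy-5-methoxy-4-pentyl-2H-chromen-2-one F1, freed from its 5-hydroxy-7-methoxy isomer by crystallisation at this cheap stage.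
- Silylation (TBSCl, imidazole, DMF) gives 7-(tert-butyldimethylsilyloxy)-5-methoxy-4-pentyl-2H-chromen-2-one F2.
- Copper hydride-catalysed asymmetric 1,4-reduction (Cu(OAc)2·H2O, DTBM-SEGPHOS, (EtO)2MeSiH, t-BuOH, PhMe; the ligand enantiomer that gives 4R is fixed on a test run) gives (4R)-7-(tert-butyldimethylsilyloxy)-5-methoxy-4-pentylchroman-2-one F3.
- Bu4NF/AcOH removes the silyl group and the fallback comes back to the route at 7, so steps 1 and 2 are bypassed.

Step 3. The acylium ion may attack C6 in place of C8, or the new enone may add HCl or be closed by the Lewis acid to a chromanone without control at C8. The fallback sets out from 7 and assembles the tigloyl group in two stages, so that no enone meets AlCl3.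
- Acylation with propanoyl chloride (AlCl3, CH2Cl2, 0 °C), a small saturated electrophile that can be used colder and has the same electronic preference for C8, should give (4R)-7-hydroxy-5-methoxy-4-pentyl-8-propanoylchroman-2-one F4.
- Soft enolisation and aldol addition to acetaldehyde (TiCl4, i-Pr2NEt, CH2Cl2, −78 °C) gives (4R)-7-hydroxy-8-(3-hydroxy-2-methylbutanoyl)-5-methoxy-4-pentylchroman-2-one F5 as a mixture at the two new centres.
- Acid-catalysed dehydration (TsOH, PhMe, 60 °C) to the conjugated (E)-enone comes back to the route at 9.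

Step 4. The alkaloid may discriminate the enone faces poorly for this less acidic, non-coumarin phenol, the closure may be slow enough for background cyclisation to compete, or the aryl lactone may transfer its acyl group to the alkaloid hydroxyl. The fallback sets out from 9, gives up catalyst control and uses the fixed C4 centre as an internal resolving handle.
- Closure under thermodynamic conditions (anhydrous K2CO3, butan-2-one, 60 °C) should give the two trans-chromanones, 11 and (4R,8S,9S)-5-methoxy-8,9-dimethyl-4-pentyl-3,4,8,9-tetrahydro-2H,10H-pyrano[2,3-f]chromene-2,10-dione F6, which are diastereomers and separable by chromatography or crystallisation.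
- F6 is recycled by renewed exposure to the same base, which equilibrates C8 through retro-oxa-Michael opening and re-closure.
- The fallback comes back to the route at 11 and bypasses steps 4 and 5.

**Further compounds**

F1 | step 1 | 7-hydroxy-5-methoxy-4-pentyl-2H-chromen-2-one | CCCCCC1=CC(=O)Oc2cc(O)cc(OC)c12
F2 | step 1 | 7-(tert-butyldimethylsilyloxy)-5-methoxy-4-pentyl-2H-chromen-2-one | CCCCCC1=CC(=O)Oc2cc(O[Si](C)(C)C(C)(C)C)cc(OC)c12
F3 | step 1 | (4R)-7-(tert-butyldimethylsilyloxy)-5-methoxy-4-pentylchroman-2-one | CCCCC[C@@H]1CC(=O)Oc2cc(O[Si](C)(C)C(C)(C)C)cc(OC)c12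
F4 | step 3 | (4R)-7-hydroxy-5-methoxy-4-pentyl-8-propanoylchroman-2-one | CCCCC[C@@H]1CC(=O)Oc2c(C(=O)CC)c(O)cc(OC)c12
F5 | step 3 | (4R)-7-hydroxy-8-(3-hydroxy-2-methylbutanoyl)-5-methoxy-4-pentylchroman-2-one (mixture at the two new centres) | CCCCC[C@@H]1CC(=O)Oc2c(C(=O)C(C)C(C)O)c(O)cc(OC)c12
F6 | step 4 | (4R,8S,9S)-5-methoxy-8,9-dimethyl-4-pentyl-3,4,8,9-tetrahydro-2H,10H-pyrano[2,3-f]chromene-2,10-dione (trans) | CCCCC[C@@H]1CC(=O)Oc2c1c(OC)cc1O[C@@H](C)[C@H](C)C(=O)c21
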